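The earlier runs and the new flask come from a simulation with constants of no real substance, noise included.

In the west run 5 mM of incoming ligand met 7.5 mM of starting complex, and the complex with two exchanged read 31.1% at 2.00 min and 30.5% at 5.00 min, flat within the scatter of 1 percentage point. The flask below has equal charges and runs to 6.0 min.

| flask | starting complex | incoming ligand | scavenger | remark | time |
|---|---|---|---|---|---|
| south-east | 5 mM | 7 mM | 6 mM | run made earlier |  |
| north-west | 5 mM | 11 mM | 6 mM | run made earlier |  |
| west | 7.5 mM | 5 mM | 6 mM | run made earlier |  |
| flask | 5.0 mM | 5.00 mM | 6.00 mM |  | 6.0 min |

- south-east (time / min: complex with two exchanged / %, complex with three exchanged / %): 1.33: 52.3, 2.5; 2.50: 59.2, 2.3; 4.00: 58.7, 3.1; 5.00: 62.0, 3.9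
- north-west (time / min: complex with two exchanged / %, complex with three exchanged / %): 1.33: 65.8, 6.3; 2.50: 69.0, 11.2; 4.00: 70.9, 13.3; 5.00: 70.7, 13.3
- west (time / min: complex with two exchanged / %, complex with three exchanged / %): 0.417: 22.2, 0; 0.833: 26.6, 1.5; 2.00: 31.1, 2.0; 5.00: 30.5, 0

(scatter of a reading: 1 percentage point)



- equivalents of incoming ligand to starting complex, everything else as given, that leave most complex with two exchanged at 6.0 min
- the amount of complex with two exchanged then, in percent of the starting complex charged
- the amount of complex with two exchanged with the amounts as given

Build the flask one process at a time. With the main step alone, each complex with two exchanged holds two incoming ligands, so incoming ligand is the limiting reagent and the ceiling is [incoming ligand]/(2[starting complex]), which is 50.0% in the flask.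

Now add further exchange. The complex with three exchanged read 0% at the end of the west run and 3.9% at the end of the south-east run, small beside the 62.0% of two-exchanged there.

Then add the rest, which you see as a shortfall of ligand. The last west reading puts 91.5% of the charged ligand into the complex with two exchanged, the last south-east reading 88.6%. The flask's ratio lies between those two runs, so I carry their mean, 90.0%, as the ligand capture, the share of charged incoming ligand found in complex with two exchanged. My reckoning for the flask is capture times ceiling, 45.0%.

The north-west run charged 11 mM of incoming ligand, more than the 10.0 mM that two exchanges on 5 mM of starting complex take, so the ligand-limited ceiling and capture do not apply there; that run read 70.7%, with 13.3% of three-exchanged.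

The forecast gave 45% as charged and 72% at 2.3 equiv, “a broad optimum and my estimate only”.

The simulation gives 46.1% as charged, and 72.4% at 2.17 equiv.

    starting complex + incoming ligand → leaving ligand + complex with one exchanged (k = 7.20 L mol⁻¹ s⁻¹)
    complex with one exchanged + incoming ligand → leaving ligand + complex with two exchanged (k = 43.0 L mol⁻¹ s⁻¹)
    leaving ligand + incoming ligand ⇌ idle adduct, settled at all times (K = 140 L mol⁻¹)
    starting complex ⇌ dormant form (K = 2.20, k = 0.0270 s⁻¹)
    complex with two exchanged + incoming ligand → leaving ligand + complex with three exchanged (k = 0.300 L mol⁻¹ s⁻¹)
    scavenger + leaving ligand → scavenged by-product (k = 340 L mol⁻¹ s⁻¹)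

Capture in the flask comes to 92.1%. At 6.00 min the half-life of starting complex by its first exchange is 76 min, far longer than the 6.0 min of the run, with incoming ligand at 0.42% of its charge. At that time the flask holds 15.5% of starting complex and 34.2% of dormant form, and its complex with two exchanged stands at 46.2% at 60.0 min. With 1.2 mM of incoming ligand, the neighbour's ceiling is 12.0%, so capture predicts 10.8%. That neighbour holds 8.88%, a capture of 74.0%, and 6.10% stands as complex with one exchanged.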